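**Retrosynthetic overview** (germacrane numbering: C1/C2 oxirane, C3 ketone, C4=C5, C6 lactone O–CH, C7, C8 tiglate carbon, C9, C10 carbinol, C11–C13 methylene lactone)
1. Last step: the C1–C2 bond and the oxirane C–O bond are made together by an intramolecular Darzens reaction of a seco α-chloromethyl enone / α-hydroxy aldehyde, closing the ten-membered carbocycle and the epoxide in one operation.
2. The seco aldehyde comes from a cis-fused α-methylene-γ-butyrolactone whose (Z)-enyne arm is a latent ClCH2C(=O) unit and whose dimethyl acetal is the latent C1 aldehyde.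
3. The lactone comes from an indium Barbier coupling (C7–C8 bond; C7 and C8 set) of a C6-silyloxy 2-(bromomethyl)enoate with a β-hydroxy aldehyde, then C8 tigloylation and acid lactonisation onto C6–OH.
4. The bromide derives from a commercial (Z)-enynol and methyl propiolate (C6 by asymmetric alkynylation); the aldehyde derives from 1,1-dimethoxyacetone (C10 by asymmetric allylboration).
5. Ring order: γ-lactone first, then ten-membered ring and oxirane simultaneously.

Assumption: in the catalyst-controlled step 4 the ligand antipode named is taken to be the one that gives the configuration drawn; if the sense proves opposite, the mirror-image ligand is used.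

**Step 1**
Reactants: 1 1,1-dimethoxypropan-2-one; 2 2-allyl-4,4,5,5-tetramethyl-1,3,2-dioxaborolane
Product: 3 (2R)-1,1-dimethoxy-2-methylpent-4-en-2-ol
Conditions: CuF(PPh3)3·2EtOH (3 mol %), iPr-DuPHOS (6 mol %) of the handedness that gives the (R)-alcohol, La(OiPr)3 (4.5 mol %), DMF, −40 °C; aq. NH4Cl
Reagents that add atoms: none
Why: Copper-catalysed enantioselective allylboration of a ketone, in which the allylcopper formed by B-to-Cu transmetalation adds through a cyclic transition state where the chiral bisphosphine distinguishes CH3 from CH(OMe)2 and sets C10 as R (any minor enantiomer becomes a separable diastereomer after step 8).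

**Step 2**
Reactants: 3 (2R)-1,1-dimethoxy-2-methylpent-4-en-2-ol
Product: 5 (3R)-3-hydroxy-4,4-dimethoxy-3-methylbutanal, via ozonide 4 (not isolated)
Conditions: O3, CH2Cl2, −78 °C; then PPh3, −78 °C → rt; used crude
Reagents that add atoms: ozone, [O-][O+]=O
Why: Ozonolysis with reductive work-up cleaves the only C=C bond to the β-hydroxy aldehyde under neutral conditions that avoid dehydration and retro-aldol, leaving C10 untouched.

**Step 3**
Reactants: 6 (2Z)-3-methylpent-2-en-4-yn-1-ol
Product: 7 (2Z)-3-methylpent-2-en-4-ynal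
Conditions: MnO2 (10 equiv), CH2Cl2, rt
Reagents that add atoms: none
Why: MnO2 allylic oxidation gives the enal without touching the alkyne or the Z geometry that becomes the C4=C5 bond.

**Step 4**
Reactants: 7 (2Z)-3-methylpent-2-en-4-ynal; 8 methyl prop-2-ynoate
Product: 10 methyl (4S,5Z)-4-hydroxy-6-methyloct-5-ene-2,7-diynoate, via alkynylzinc 9 (not isolated)
Conditions: 8 (2.8 equiv), Me2Zn (2.9 equiv), (R,R)-ProPhenol (10 mol %), Ph3P=O (20 mol %), toluene, 0 °C; aq. NH4Cl
Reagents that add atoms: none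
Why: Zinc–ProPhenol catalysed asymmetric alkynylation of an enal (Trost type), in which only the far more acidic propiolate C–H is zincated and the chiral dinuclear zinc catalyst delivers the alkynyl group to one aldehyde face, setting C6 (4S in 10).

**Step 5**
Reactants: 10 methyl (4S,5Z)-4-hydroxy-6-methyloct-5-ene-2,7-diynoate
Product: 11 methyl (4S,5Z)-6-methyl-4-(triethylsilyloxy)oct-5-ene-2,7-diynoate
Conditions: Et3SiOTf, 2,6-lutidine, CH2Cl2, −78 °C
Reagents that add atoms: triethylsilyl trifluoromethanesulfonate, CC[Si](CC)(CC)OS(=O)(=O)C(F)(F)F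
Why: Silyl ether formation with a non-nucleophilic base (no aza-Michael addition to the ynoate) blocks the C6 hydroxyl so that it cannot close a butenolide in the following steps.

**Step 6**
Reactants: 11 methyl (4S,5Z)-6-methyl-4-(triethylsilyloxy)oct-5-ene-2,7-diynoate
Product: 13 methyl (2Z,4S,5Z)-2-(hydroxymethyl)-6-methyl-4-(triethylsilyloxy)octa-2,5-dien-7-ynoate, via alkenylalane 12 (not isolated)
Conditions: i-Bu2AlH (1.2 equiv), HMPA (2 equiv), THF, 0 °C; then CH2O (gas), −20 → 0 °C; Rochelle salt work-up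
Reagents that add atoms: formaldehyde, C=O
Why: Conjugate hydroalumination of the ynoate by i-Bu2AlH–HMPA gives the α-alumino enoate, which is hydroxymethylated by formaldehyde (vinylalumination, giving a Baylis–Hillman-type product); the C2=C3 geometry is of no consequence later.

**Step 7**
Reactants: 13 methyl (2Z,4S,5Z)-2-(hydroxymethyl)-6-methyl-4-(triethylsilyloxy)octa-2,5-dien-7-ynoate
Product: 14 methyl (2E,4S,5Z)-2-(bromomethyl)-6-methyl-4-(triethylsilyloxy)octa-2,5-dien-7-ynoate
Conditions: CBr4, PPh3, CH2Cl2, −20 → 0 °C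
Reagents that add atoms: carbon tetrabromide, BrC(Br)(Br)Br
Why: Appel reaction converts the primary allylic alcohol into the bromide by SN2 displacement under neutral conditions that leave silyl ether, ester and alkyne intact.

**Step 8**
Reactants: 14 methyl (2E,4S,5Z)-2-(bromomethyl)-6-methyl-4-(triethylsilyloxy)octa-2,5-dien-7-ynoate; 5 (3R)-3-hydroxy-4,4-dimethoxy-3-methylbutanal
Product: 16 methyl (3R,4S,5Z)-3-[(1R,3R)-1,3-dihydroxy-4,4-dimethoxy-3-methylbutyl]-6-methyl-2-methylidene-4-(triethylsilyloxy)oct-5-en-7-ynoate, via allylindium 15 (not isolated)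
Conditions: In powder (2 equiv), 5 (1.3 equiv), THF/H2O 1:1, 0 °C → rt; neutral work-up, kept cold
Reagents that add atoms: none
Why: Indium-mediated Barbier allylation (SE2′) through a chair transition state in which the equilibrating allylindium reacts as the isomer with C6 trans to the ester and so gives the syn adduct; the C6 stereocentre (C6–H eclipsing the alkene, alkenyl arm anti to the incoming aldehyde) fixes C7 as R, and indium chelation by the β-hydroxyl of 5 favours the 8,10-anti carbinol, C8 as R.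

**Step 9**
Reactants: 16 methyl (3R,4S,5Z)-3-[(1R,3R)-1,3-dihydroxy-4,4-dimethoxy-3-methylbutyl]-6-methyl-2-methylidene-4-(triethylsilyloxy)oct-5-en-7-ynoate; 17 (2E)-2-methylbut-2-enoyl chloride
Product: 18 methyl (3R,4S,5Z)-3-[(1R,3R)-3-hydroxy-4,4-dimethoxy-3-methyl-1-{[(2E)-2-methylbut-2-enoyl]oxy}butyl]-6-methyl-2-methylidene-4-(triethylsilyloxy)oct-5-en-7-ynoate
Conditions: pyridine, DMAP (0.1 equiv), CH2Cl2, 0 °C
Reagents that add atoms: none
Why: DMAP-catalysed acylation esterifies the secondary C8 hydroxyl while the tertiary C10 hydroxyl is too hindered to react, and doing it on the open hydroxy ester removes the only hydroxyl that could lactonise in the wrong direction.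

**Step 10**
Reactants: 18 methyl (3R,4S,5Z)-3-[(1R,3R)-3-hydroxy-4,4-dimethoxy-3-methyl-1-{[(2E)-2-methylbut-2-enoyl]oxy}butyl]-6-methyl-2-methylidene-4-(triethylsilyloxy)oct-5-en-7-ynoate
Product: 20 (1R,3R)-3-hydroxy-4,4-dimethoxy-3-methyl-1-[(2S,3R)-4-methylidene-2-[(1Z)-2-methylbut-1-en-3-yn-1-yl]-5-oxooxolan-3-yl]butyl (2E)-2-methylbut-2-enoate, via hydroxy ester 19 (not isolated)
Conditions: TsOH·H2O (0.2 equiv), MeOH (10 equiv), CH2Cl2, 0 °C → rt
Reagents that add atoms: none
Why: Acid methanolysis removes the allylic silyl ether and the freed C6 hydroxyl closes onto the acrylate ester (acid-catalysed γ-lactonisation, the first ring), the C6/C7 relationship set in step 8 giving the cis-fused α-methylene lactone while the dimethyl acetal is unchanged in methanol.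

**Step 11**
Reactants: 20 (1R,3R)-3-hydroxy-4,4-dimethoxy-3-methyl-1-[(2S,3R)-4-methylidene-2-[(1Z)-2-methylbut-1-en-3-yn-1-yl]-5-oxooxolan-3-yl]butyl (2E)-2-methylbut-2-enoate
Product: 21 (1R,3R)-1-[(2S,3R)-2-[(1Z)-4-chloro-2-methyl-3-oxobut-1-en-1-yl]-4-methylidene-5-oxooxolan-3-yl]-3-hydroxy-4,4-dimethoxy-3-methylbutyl (2E)-2-methylbut-2-enoate
Conditions: Ph3PAuNTf2 (5 mol %), 8-methylquinoline N-oxide (1.5 equiv), MsOH (1.2 equiv), ClCH2CH2Cl, rt
Reagents that add atoms: 8-methylquinoline N-oxide, Cc1cccc2ccc[n+]([O-])c12; 1,2-dichloroethane, ClCCCl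
Why: Gold-catalysed alkyne oxidation, in which the N-oxide adds to the gold-activated terminal alkyne at the internal carbon to give an α-oxo gold carbene at C2 that abstracts chloride from the solvent and is protodeaurated to the chloromethyl ketone, the Z-enone geometry being already in place.

**Step 12**
Reactants: 21 (1R,3R)-1-[(2S,3R)-2-[(1Z)-4-chloro-2-methyl-3-oxobut-1-en-1-yl]-4-methylidene-5-oxooxolan-3-yl]-3-hydroxy-4,4-dimethoxy-3-methylbutyl (2E)-2-methylbut-2-enoate
Product: 22 (1R,3R)-1-[(2S,3R)-2-[(1Z)-4-chloro-2-methyl-3-oxobut-1-en-1-yl]-4-methylidene-5-oxooxolan-3-yl]-3-hydroxy-3-methyl-4-oxobutyl (2E)-2-methylbut-2-enoate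
Conditions: CF3CO2H/H2O 9:1, CH2Cl2, 0 °C; azeotroped with toluene, used crude
Reagents that add atoms: water, O
Why: Acid-catalysed acetal hydrolysis unmasks the non-enolisable α-hydroxy aldehyde, and ester, lactone, enone and C–Cl bond are stable to cold aqueous acid.

**Step 13**
Reactants: 22 (1R,3R)-1-[(2S,3R)-2-[(1Z)-4-chloro-2-methyl-3-oxobut-1-en-1-yl]-4-methylidene-5-oxooxolan-3-yl]-3-hydroxy-3-methyl-4-oxobutyl (2E)-2-methylbut-2-enoate
Product: 24 (1R,2R,4Z,6S,7R,8R,10R)-1,2-epoxy-10-hydroxy-3-oxogermacra-4,11(13)-dien-12,6-olid-8-yl (2E)-2-methylbut-2-enoate, via chlorohydrin alkoxide 23 (not isolated)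
Conditions: 22 (0.001 M in THF), LiN(SiMe3)2 (2.1 equiv), −78 °C, then −78 → −10 °C; aq. NH4Cl
Reagents that add atoms: none
Why: Proposed new method: an intramolecular Darzens condensation used as a macrocyclisation, in which the lithium enolate of the chloromethyl ketone adds to the aldehyde held in a five-membered lithium chelate with the C10 alkoxide (Cram chelate, attack past the methyl group gives 1R), the reversible aldol drains through the anti chlorohydrin alkoxide that displaces chloride by SN2 to give the trans oxirane (2R), so that the ten-membered carbocycle and the epoxide form together; the closest known chemistry is the intermolecular Darzens reaction of α-chloro ketones with non-enolisable aldehydes and aldol or Reformatsky closures of medium rings.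

**Compound list**
1 | 1,1-dimethoxypropan-2-one (pyruvaldehyde dimethyl acetal) | CC(=O)C(OC)OC | starting material
2 | 2-allyl-4,4,5,5-tetramethyl-1,3,2-dioxaborolane (allylboronic acid pinacol ester) | C=CCB1OC(C)(C)C(C)(C)O1 | starting material
3 | (2R)-1,1-dimethoxy-2-methylpent-4-en-2-ol | COC(OC)[C@](C)(O)CC=C | intermediate
4 | (2R)-1,1-dimethoxy-2-methyl-3-(1,2,4-trioxolan-3-yl)propan-2-ol (secondary ozonide, both epimers at the trioxolane carbon) | COC(OC)[C@](C)(O)CC1OCOO1 | intermediate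
5 | (3R)-3-hydroxy-4,4-dimethoxy-3-methylbutanal | COC(OC)[C@](C)(O)CC=O | intermediate
6 | (2Z)-3-methylpent-2-en-4-yn-1-ol | OC/C=C(/C)C#C | starting material
7 | (2Z)-3-methylpent-2-en-4-ynal | O=C/C=C(/C)C#C | intermediate
8 | methyl prop-2-ynoate (methyl propiolate) | C#CC(=O)OC | starting material
9 | methyl 3-(methylzincio)prop-2-ynoate (alkynylzinc) | C[Zn]C#CC(=O)OC | intermediate
10 | methyl (4S,5Z)-4-hydroxy-6-methyloct-5-ene-2,7-diynoate | COC(=O)C#C[C@@H](O)/C=C(/C)C#C | intermediate
11 | methyl (4S,5Z)-6-methyl-4-(triethylsilyloxy)oct-5-ene-2,7-diynoate | COC(=O)C#C[C@@H](O[Si](CC)(CC)CC)/C=C(/C)C#C | intermediate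
12 | methyl (2E,4S,5Z)-2-(diisobutylalumanyl)-6-methyl-4-(triethylsilyloxy)octa-2,5-dien-7-ynoate (alkenylalane) | COC(=O)/C([Al](CC(C)C)CC(C)C)=C\[C@@H](O[Si](CC)(CC)CC)/C=C(/C)C#C | intermediate
13 | methyl (2Z,4S,5Z)-2-(hydroxymethyl)-6-methyl-4-(triethylsilyloxy)octa-2,5-dien-7-ynoate | COC(=O)/C(CO)=C\[C@@H](O[Si](CC)(CC)CC)/C=C(/C)C#C | intermediate
14 | methyl (2E,4S,5Z)-2-(bromomethyl)-6-methyl-4-(triethylsilyloxy)octa-2,5-dien-7-ynoate | COC(=O)/C(CBr)=C\[C@@H](O[Si](CC)(CC)CC)/C=C(/C)C#C | intermediate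
15 | methyl (2E,4S,5Z)-2-[(dibromoindiganyl)methyl]-6-methyl-4-(triethylsilyloxy)octa-2,5-dien-7-ynoate (allylindium; σ-allyl isomers interconvert) | COC(=O)/C(C[In](Br)Br)=C\[C@@H](O[Si](CC)(CC)CC)/C=C(/C)C#C | intermediate
16 | methyl (3R,4S,5Z)-3-[(1R,3R)-1,3-dihydroxy-4,4-dimethoxy-3-methylbutyl]-6-methyl-2-methylidene-4-(triethylsilyloxy)oct-5-en-7-ynoate | C=C(C(=O)OC)[C@@H]([C@@H](O[Si](CC)(CC)CC)/C=C(/C)C#C)[C@H](O)C[C@@](C)(O)C(OC)OC | intermediate
17 | (2E)-2-methylbut-2-enoyl chloride (tigloyl chloride) | C/C=C(\C)C(Cl)=O | starting material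
18 | methyl (3R,4S,5Z)-3-[(1R,3R)-3-hydroxy-4,4-dimethoxy-3-methyl-1-{[(2E)-2-methylbut-2-enoyl]oxy}butyl]-6-methyl-2-methylidene-4-(triethylsilyloxy)oct-5-en-7-ynoate | C=C(C(=O)OC)[C@@H]([C@@H](O[Si](CC)(CC)CC)/C=C(/C)C#C)[C@H](OC(=O)/C(C)=C/C)C[C@@](C)(O)C(OC)OC | intermediate
19 | methyl (3S,4S,5Z)-4-hydroxy-3-[(1R,3R)-3-hydroxy-4,4-dimethoxy-3-methyl-1-{[(2E)-2-methylbut-2-enoyl]oxy}butyl]-6-methyl-2-methylideneoct-5-en-7-ynoate (hydroxy ester) | C=C(C(=O)OC)[C@@H]([C@@H](O)/C=C(/C)C#C)[C@H](OC(=O)/C(C)=C/C)C[C@@](C)(O)C(OC)OC | intermediate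
20 | (1R,3R)-3-hydroxy-4,4-dimethoxy-3-methyl-1-[(2S,3R)-4-methylidene-2-[(1Z)-2-methylbut-1-en-3-yn-1-yl]-5-oxooxolan-3-yl]butyl (2E)-2-methylbut-2-enoate | C=C1C(=O)O[C@@H](/C=C(/C)C#C)[C@H]1[C@H](OC(=O)/C(C)=C/C)C[C@@](C)(O)C(OC)OC | intermediate
21 | (1R,3R)-1-[(2S,3R)-2-[(1Z)-4-chloro-2-methyl-3-oxobut-1-en-1-yl]-4-methylidene-5-oxooxolan-3-yl]-3-hydroxy-4,4-dimethoxy-3-methylbutyl (2E)-2-methylbut-2-enoate | C=C1C(=O)O[C@@H](/C=C(/C)C(=O)CCl)[C@H]1[C@H](OC(=O)/C(C)=C/C)C[C@@](C)(O)C(OC)OC | intermediate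
22 | (1R,3R)-1-[(2S,3R)-2-[(1Z)-4-chloro-2-methyl-3-oxobut-1-en-1-yl]-4-methylidene-5-oxooxolan-3-yl]-3-hydroxy-3-methyl-4-oxobutyl (2E)-2-methylbut-2-enoate | C=C1C(=O)O[C@@H](/C=C(/C)C(=O)CCl)[C@H]1[C@H](OC(=O)/C(C)=C/C)C[C@@](C)(O)C=O | intermediate
23 | dilithium alkoxide of the macrocyclic (1S,2S)-2-chloro-1,10-dihydroxy-3-oxo chlorohydrin (germacrane numbering; anti aldol adduct) | C=C1C(=O)O[C@H]2/C=C(/C)C(=O)[C@@H](Cl)[C@@H](O[Li])[C@](C)(O[Li])C[C@@H](OC(=O)/C(C)=C/C)[C@@H]12 | intermediate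
24 | (1R,2R,4Z,6S,7R,8R,10R)-1,2-epoxy-10-hydroxy-3-oxogermacra-4,11(13)-dien-12,6-olid-8-yl (2E)-2-methylbut-2-enoate (germacrane numbering; CNP0383091.1) | C=C1C(=O)O[C@H]2/C=C(/C)C(=O)[C@@H]3O[C@H]3[C@](C)(O)C[C@@H](OC(=O)/C(C)=C/C)[C@@H]12 | target

**Step count**
Total steps: 13. Longest linear sequence: 11 steps (6 → 24, steps 3 to 13); the other branch (1 → 5, steps 1 and 2) joins at step 8.

**Three steps most likely to fail**

Step 13 (Darzens macrocyclisation). Closing a ten-membered ring by a reversible aldol is entropically and transannularly costly. It competes with intermolecular aldol, with Michael addition of the enolate to the methylene lactone, and with attack on the wrong aldehyde face. The fallback sets out from 22 and comes back at 24. A chromium Reformatsky macrocyclisation (CrCl2, LiI cat., THF, 0.002 M) gives the macrocyclic β-hydroxy ketone F1. MsCl/Et3N converts it into the C1 mesylate F2, which DBU eliminates to the (1E)-dienone F3. Nucleophilic epoxidation of the more electrophilic disubstituted enone (t-BuOOH, DBU, CH2Cl2, 0 °C) from the outer face of the ring then gives 24. This separates ring closure from epoxide formation.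

Step 8 (indium Barbier coupling). Control of the C7 configuration by the C6 silyloxy stereocentre is not secured by close precedent. The allylindium could also lose silanolate to give a diene, or the adduct could lactonise onto C8–OH. The fallback sets out from 14 and comes back at 16. Palladium-catalysed borylation (B2pin2, Pd2(dba)3 cat., DMSO) gives the configurationally defined allylboronate F4 (C6 trans to the ester), which cannot eliminate. It adds to aldehyde 5 under chiral phosphoric acid catalysis (TRIP of the appropriate hand, toluene, −30 °C) through a closed chair transition state, so the syn relationship comes from the boronate geometry and the aldehyde face from the catalyst. Mild aqueous work-up gives 16.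

Step 11 (gold oxidation of the enyne). The α-oxo gold carbene sits in a molecule with a lactone, a free tertiary alcohol and an acid-labile acetal; over-oxidation or interception by these groups could erode the yield. The fallback sets out from 20 and comes back at 21. NBS with AgNO3 (cat.) in acetone gives the bromoalkyne F5. Gold-catalysed hydration (XPhosAuNTf2, 3 equiv H2O, ClCH2CH2Cl, rt) gives the bromomethyl ketone F6. LiCl in acetone exchanges bromide for chloride and gives 21.

**Further compounds**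
F1 | step 13 | (4Z,6S,7R,8R,10R)-1,10-dihydroxy-3-oxogermacra-4,11(13)-dien-12,6-olid-8-yl (2E)-2-methylbut-2-enoate (macrocyclic β-hydroxy ketone, either C1 epimer) | C=C1C(=O)O[C@H]2/C=C(/C)C(=O)CC(O)[C@](C)(O)C[C@@H](OC(=O)/C(C)=C/C)[C@@H]12
F2 | step 13 | C1 methanesulfonate of F1 | C=C1C(=O)O[C@H]2/C=C(/C)C(=O)CC(OS(C)(=O)=O)[C@](C)(O)C[C@@H](OC(=O)/C(C)=C/C)[C@@H]12
F3 | step 13 | (1E,4Z,6S,7R,8R,10R)-10-hydroxy-3-oxogermacra-1,4,11(13)-trien-12,6-olid-8-yl (2E)-2-methylbut-2-enoate | C=C1C(=O)O[C@H]2/C=C(/C)C(=O)/C=C/[C@](C)(O)C[C@@H](OC(=O)/C(C)=C/C)[C@@H]12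
F4 | step 8 | methyl (2E,4S,5Z)-6-methyl-2-[(4,4,5,5-tetramethyl-1,3,2-dioxaborolan-2-yl)methyl]-4-(triethylsilyloxy)octa-2,5-dien-7-ynoate | COC(=O)/C(CB1OC(C)(C)C(C)(C)O1)=C/[C@@H](O[Si](CC)(CC)CC)/C=C(/C)C#C
F5 | step 11 | (1R,3R)-1-[(2S,3R)-2-[(1Z)-4-bromo-2-methylbut-1-en-3-yn-1-yl]-4-methylidene-5-oxooxolan-3-yl]-3-hydroxy-4,4-dimethoxy-3-methylbutyl (2E)-2-methylbut-2-enoate | C=C1C(=O)O[C@@H](/C=C(/C)C#CBr)[C@H]1[C@H](OC(=O)/C(C)=C/C)C[C@@](C)(O)C(OC)OC
F6 | step 11 | (1R,3R)-1-[(2S,3R)-2-[(1Z)-4-bromo-2-methyl-3-oxobut-1-en-1-yl]-4-methylidene-5-oxooxolan-3-yl]-3-hydroxy-4,4-dimethoxy-3-methylbutyl (2E)-2-methylbut-2-enoate | C=C1C(=O)O[C@@H](/C=C(/C)C(=O)CBr)[C@H]1[C@H](OC(=O)/C(C)=C/C)C[C@@](C)(O)C(OC)OC
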